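The route cuts the bond between C2 of the pyran ring (ring C) and the ipso carbon of the trihydroxyphenyl ring (ring B). The key step exploits the cis relationship between the C3 oxygen and ring B at C2. The C3 oxygen and the lactol oxygen of an enantiopure chroman-2,3-diol hold ring B on boron as a cis-fused cyclic boronate. Ionisation at C2 then lets the aryl group shift from boron to C2 on the face of the C3–O bond, which forms the C2–aryl bond and sets C2 in one operation. The C3 centre comes from methyl (R)-glycidate; esterification and hydrogenolysis finish the synthesis.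

Key step: step 6

Assumption: lactol 5 is carried as a mixture of C2 epimers; this does not matter, because C2 is ionised and set anew in step 6.

Step 1
Reactants: 1 3,5-bis(benzyloxy)phenol; 2 methyl (R)-glycidate
Product: 4 (3R)-5,7-bis(benzyloxy)-3-hydroxychroman-2-one, via hydroxy ester 3 (not isolated)
Conditions: Sc(OTf)3 (10 mol %), CH2Cl2/HFIP, 0 °C → rt; then PPTS (cat.), toluene, 70 °C
Reagents that add atoms: none
Why: Lewis-acid-promoted Friedel–Crafts alkylation: the phloroglucinol-type ring of 1 should open the activated epoxide at its unsubstituted CH2 carbon, ortho to the free hydroxyl (two equivalent sites, less hindered than C4 between the benzyloxy groups), so the glycidate stereocentre is untouched and becomes C3 (R), and only this ortho adduct can lactonise under PPTS.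

Step 2
Reactants: 4 (3R)-5,7-bis(benzyloxy)-3-hydroxychroman-2-one
Product: 5 (3R)-5,7-bis(benzyloxy)chroman-2,3-diol (lactol, C2 epimers)
Conditions: i-Bu2AlH (2.2 equiv), CH2Cl2, −78 °C; aq. potassium sodium tartrate
Reagents that add atoms: none
Why: Partial reduction of a lactone to a lactol with i-Bu2AlH at −78 °C; the aluminium hemiacetal should be held by chelation to the neighbouring C3 alkoxide, and C3 is not affected.

Step 3
Reactants: 6 5-bromo-1,2,3-trimethoxybenzene
Product: 7 5-bromobenzene-1,2,3-triol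
Conditions: BBr3 (3.5 equiv), CH2Cl2, −78 °C → rt; H2O
Reagents that add atoms: none
Why: Lewis-acid cleavage of aryl methyl ethers: BBr3 binds each methoxy oxygen and bromide removes the methyl group by SN2 attack.

Step 4
Reactants: 7 5-bromobenzene-1,2,3-triol
Product: 8 5-bromo-1,2,3-tris(benzyloxy)benzene
Conditions: BnBr (3.3 equiv), K2CO3, DMF, 60 °C, N2
Reagents that add atoms: benzyl bromide, BrCc1ccccc1
Why: Williamson ether synthesis on the three phenoxides, run under nitrogen because the pyrogallol is air-sensitive in base.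

Step 5
Reactants: 8 5-bromo-1,2,3-tris(benzyloxy)benzene
Product: 11 [3,4,5-tris(benzyloxy)phenyl]boronic acid, via aryllithium 9 (not isolated), via lithium borate 10 (not isolated)
Conditions: n-BuLi, THF, −78 °C; B(Oi-Pr)3, −78 °C → rt; 1 M HCl
Reagents that add atoms: triisopropyl borate, CC(C)OB(OC(C)C)OC(C)C; water, O
Why: Bromine–lithium exchange should outrun any attack on the benzyl ethers at −78 °C, and the aryllithium is trapped by the borate ester and hydrolysed to the boronic acid.

Step 6
Reactants: 5 (3R)-5,7-bis(benzyloxy)chroman-2,3-diol; 11 [3,4,5-tris(benzyloxy)phenyl]boronic acid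
Product: 13 (2R,3R)-5,7-bis(benzyloxy)-2-[3,4,5-tris(benzyloxy)phenyl]chroman-3-ol, via cyclic boronate 12 (not isolated)
Conditions: 4 Å molecular sieves, CH2Cl2, rt; then BF3·OEt2 (2.5 equiv), −78 → −20 °C, high dilution; aq. NaHCO3
Reagents that add atoms: none
Why: Proposed new method: BF3 ionises the exocyclic anomeric C2–O bond of the cis-fused dioxaborolane 12 to the ring-C oxocarbenium ion (stabilised by O1), the released B–O oxygen and fluoride make boron four-coordinate, and the electron-rich aryl group then shifts from boron to C2 through a five-membered cyclic transition state (ipso carbon, B, O3, C3, C2). The closest known reaction types are the hydroxyl-directed, cis-selective transfer of aryl and alkenyl groups from boronates to cyclic N-acyliminium ions under BF3·OEt2 and the Petasis borono-Mannich reaction of α-hydroxy aldehydes; here the iminium ion is replaced by a chroman-2-yl oxocarbenium ion. No ring is closed: ring C is already present and the five-membered boronate ring is opened. The new stereocentre C2 is controlled by C3, because the aryl group can only reach the face of C2 on which the C3–O–B tether lies, which should give the 2,3-cis (2R,3R) product that an untethered nucleophile would not favour. The step needs arylation at C2 to outrun Friedel–Crafts attack by the electron-rich ring A of a second molecule and loss of H3 towards the chroman-3-one enol; intramolecular delivery, low temperature, dilution and the absence of a second free boron nucleophile are meant to secure this.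

Step 7
Reactants: 14 methyl 3,4-dihydroxy-5-methoxybenzoate
Product: 15 methyl 3,4-bis(benzyloxy)-5-methoxybenzoate
Conditions: BnBr (2.2 equiv), K2CO3, DMF, 60 °C
Reagents that add atoms: benzyl bromide, BrCc1ccccc1
Why: Williamson ether synthesis on the two phenoxides.

Step 8
Reactants: 15 methyl 3,4-bis(benzyloxy)-5-methoxybenzoate
Product: 16 3,4-bis(benzyloxy)-5-methoxybenzoic acid
Conditions: LiOH, THF/MeOH/H2O, 50 °C; then 1 M HCl
Reagents that add atoms: lithium hydroxide, [Li+].[OH-]
Why: Saponification of the methyl ester; the benzyl and methyl ethers are inert to hydroxide.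

Step 9
Reactants: 13 (2R,3R)-5,7-bis(benzyloxy)-2-[3,4,5-tris(benzyloxy)phenyl]chroman-3-ol; 16 3,4-bis(benzyloxy)-5-methoxybenzoic acid
Product: 17 (2R,3R)-5,7-bis(benzyloxy)-2-[3,4,5-tris(benzyloxy)phenyl]chroman-3-yl 3,4-bis(benzyloxy)-5-methoxybenzoate
Conditions: DCC, DMAP (cat.), CH2Cl2, rt
Reagents that add atoms: none
Why: Steglich esterification: DMAP carries the acyl group from the O-acylisourea to the hindered axial C3 hydroxyl without touching the configuration at C2 or C3.

Step 10
Reactants: 17 (2R,3R)-5,7-bis(benzyloxy)-2-[3,4,5-tris(benzyloxy)phenyl]chroman-3-yl 3,4-bis(benzyloxy)-5-methoxybenzoate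
Product: 18 (-)-epigallocatechin 3-(3-methyl-gallate)
Conditions: H2 (1 atm), Pd(OH)2/C, THF/MeOH, rt; filtration under N2
Reagents that add atoms: none
Why: Heterogeneous hydrogenolysis of the seven O-benzyl groups; the aryl methyl ether, the ester and the cyclic benzylic C2–O1 bond should survive under neutral conditions at room temperature, and no stereocentre is touched.

Compound list
1 | 3,5-bis(benzyloxy)phenol | Oc1cc(OCc2ccccc2)cc(OCc2ccccc2)c1 | starting material
2 | methyl (R)-glycidate | COC(=O)[C@H]1CO1 | starting material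
3 | methyl (2R)-3-[2,4-bis(benzyloxy)-6-hydroxyphenyl]-2-hydroxypropanoate | O[C@@H](C(=O)OC)Cc1c(O)cc(OCc2ccccc2)cc1OCc1ccccc1 | intermediate
4 | (3R)-5,7-bis(benzyloxy)-3-hydroxychroman-2-one | O[C@@H]1Cc2c(OCc3ccccc3)cc(OCc3ccccc3)cc2OC1=O | intermediate
5 | (3R)-5,7-bis(benzyloxy)chroman-2,3-diol (C2 epimers) | O[C@@H]1Cc2c(OCc3ccccc3)cc(OCc3ccccc3)cc2OC1O | intermediate
6 | 5-bromo-1,2,3-trimethoxybenzene | COc1cc(Br)cc(OC)c1OC | starting material
7 | 5-bromobenzene-1,2,3-triol | Oc1cc(Br)cc(O)c1O | intermediate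
8 | 5-bromo-1,2,3-tris(benzyloxy)benzene | Brc1cc(OCc2ccccc2)c(OCc2ccccc2)c(OCc2ccccc2)c1 | intermediate
9 | [3,4,5-tris(benzyloxy)phenyl]lithium | [Li]c1cc(OCc2ccccc2)c(OCc2ccccc2)c(OCc2ccccc2)c1 | intermediate
10 | lithium triisopropoxy[3,4,5-tris(benzyloxy)phenyl]borate | [Li+].CC(C)O[B-](OC(C)C)(OC(C)C)c1cc(OCc2ccccc2)c(OCc2ccccc2)c(OCc2ccccc2)c1 | intermediate
11 | [3,4,5-tris(benzyloxy)phenyl]boronic acid | OB(O)c1cc(OCc2ccccc2)c(OCc2ccccc2)c(OCc2ccccc2)c1 | intermediate
12 | (2S,3R)-5,7-bis(benzyloxy)chroman-2,3-diyl [3,4,5-tris(benzyloxy)phenyl]boronate (cis-fused 1,3,2-dioxaborolane) | B1(c2cc(OCc3ccccc3)c(OCc4ccccc4)c(OCc5ccccc5)c2)O[C@@H]6Cc7c(OCc8ccccc8)cc(OCc9ccccc9)cc7O[C@@H]6O1 | intermediate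
13 | (2R,3R)-5,7-bis(benzyloxy)-2-[3,4,5-tris(benzyloxy)phenyl]chroman-3-ol | O[C@@H]1Cc2c(OCc3ccccc3)cc(OCc3ccccc3)cc2O[C@@H]1c4cc(OCc5ccccc5)c(OCc6ccccc6)c(OCc7ccccc7)c4 | intermediate
14 | methyl 3,4-dihydroxy-5-methoxybenzoate | COC(=O)c1cc(O)c(O)c(OC)c1 | starting material
15 | methyl 3,4-bis(benzyloxy)-5-methoxybenzoate | COC(=O)c1cc(OC)c(OCc2ccccc2)c(OCc2ccccc2)c1 | intermediate
16 | 3,4-bis(benzyloxy)-5-methoxybenzoic acid | OC(=O)c1cc(OC)c(OCc2ccccc2)c(OCc2ccccc2)c1 | intermediate
17 | (2R,3R)-5,7-bis(benzyloxy)-2-[3,4,5-tris(benzyloxy)phenyl]chroman-3-yl 3,4-bis(benzyloxy)-5-methoxybenzoate | COc1cc(C(=O)O[C@@H]2Cc3c(OCc4ccccc4)cc(OCc4ccccc4)cc3O[C@@H]2c2cc(OCc3ccccc3)c(OCc3ccccc3)c(OCc3ccccc3)c2)cc(OCc2ccccc2)c1OCc1ccccc1 | intermediate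
18 | (-)-epigallocatechin 3-(3-methyl-gallate) | COc1cc(C(=O)O[C@@H]2Cc3c(O)cc(O)cc3O[C@@H]2c2cc(O)c(O)c(O)c2)cc(O)c1O | target

Total steps: 10. Longest linear sequence: 6 steps (steps 3, 4, 5, 6, 9, 10).

Steps most likely to fail

Step 6 (proposed new method). The aryl shift from boron may be too slow. The oxocarbenium ion would then be consumed by Friedel–Crafts attack of ring A of a second molecule or by loss of H3, or the boronate may ionise at the wrong C–O bond. The fallback uses known chemistry, sets out from lactone 4 and aryllithium 9, and comes back at 13. Addition of 9 (2.1 equiv, THF, −78 °C; the first equivalent deprotonates the hydroxyl) to 4 should give (2R)-3-[2,4-bis(benzyloxy)-6-hydroxyphenyl]-2-hydroxy-1-[3,4,5-tris(benzyloxy)phenyl]propan-1-one F1, in equilibrium with its cyclic hemiketal. Chelation-controlled reduction with Zn(BH4)2 (Et2O, −20 °C) should give the anti triol (1S,2R)-3-[2,4-bis(benzyloxy)-6-hydroxyphenyl]-1-[3,4,5-tris(benzyloxy)phenyl]propane-1,2-diol F2. Mitsunobu cyclisation (PPh3, DIAD, THF, 0 °C) then lets the phenol displace the activated benzylic hydroxyl with inversion, which should close ring C with the 2,3-cis arrangement of 13. The C2–aryl bond is thus still formed by joining the same two fragments, but C2 is set over two further steps.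

Step 1. Alkylation may take place para to the hydroxyl (C4, between the two benzyloxy groups) or at oxygen, and the ester-deactivated epoxide may open sluggishly. The fallback sets out from 1 and comes back at 5. Ortho-specific formylation through the magnesium phenoxide (MgCl2, Et3N, paraformaldehyde, MeCN, reflux) should give 2,4-bis(benzyloxy)-6-hydroxybenzaldehyde F3. Wittig reaction with (triphenylphosphoranylidene)acetaldehyde (toluene, 80 °C) should give (E)-3-[2,4-bis(benzyloxy)-6-hydroxyphenyl]prop-2-enal F4. Organocatalytic conjugate transfer hydrogenation (Hantzsch ester, dibenzylammonium trifluoroacetate cat., THF) should give 5,7-bis(benzyloxy)chroman-2-ol F5. L-Proline-catalysed α-aminoxylation with nitrosobenzene (CHCl3, 0 °C), which installs oxygen with the (R) sense for L-proline, should give (3R)-5,7-bis(benzyloxy)-3-[(phenylamino)oxy]chroman-2-ol F6. N–O cleavage (Zn dust, AcOH/THF) then gives 5.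

Step 2. The aluminium hemiacetal may open (the phenoxide is a good leaving group) and be reduced further to the diol. The fallback sets out from 4 and comes back at 5. Aminolysis of the lactone with MeNH(OMe)·HCl and AlMe3 (CH2Cl2, 0 °C) should give the Weinreb amide (2R)-3-[2,4-bis(benzyloxy)-6-hydroxyphenyl]-2-hydroxy-N-methoxy-N-methylpropanamide F7. Its chelated tetrahedral intermediate stops LiAlH4 reduction (THF, −78 → 0 °C) at the aldehyde stage, and the aldehyde closes to 5 on work-up.

Further compounds
F1 | step 6 | (2R)-3-[2,4-bis(benzyloxy)-6-hydroxyphenyl]-2-hydroxy-1-[3,4,5-tris(benzyloxy)phenyl]propan-1-one | O[C@@H](C(=O)c1cc(OCc2ccccc2)c(OCc2ccccc2)c(OCc2ccccc2)c1)Cc1c(O)cc(OCc2ccccc2)cc1OCc1ccccc1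
F2 | step 6 | (1S,2R)-3-[2,4-bis(benzyloxy)-6-hydroxyphenyl]-1-[3,4,5-tris(benzyloxy)phenyl]propane-1,2-diol | O[C@@H]([C@@H](O)c1cc(OCc2ccccc2)c(OCc2ccccc2)c(OCc2ccccc2)c1)Cc1c(O)cc(OCc2ccccc2)cc1OCc1ccccc1
F3 | step 1 | 2,4-bis(benzyloxy)-6-hydroxybenzaldehyde | O=Cc1c(O)cc(OCc2ccccc2)cc1OCc1ccccc1
F4 | step 1 | (E)-3-[2,4-bis(benzyloxy)-6-hydroxyphenyl]prop-2-enal | O=C/C=C/c1c(O)cc(OCc2ccccc2)cc1OCc1ccccc1
F5 | step 1 | 5,7-bis(benzyloxy)chroman-2-ol | OC1CCc2c(OCc3ccccc3)cc(OCc3ccccc3)cc2O1
F6 | step 1 | (3R)-5,7-bis(benzyloxy)-3-[(phenylamino)oxy]chroman-2-ol | c1ccccc1NO[C@@H]2Cc3c(OCc4ccccc4)cc(OCc4ccccc4)cc3OC2O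
F7 | step 2 | (2R)-3-[2,4-bis(benzyloxy)-6-hydroxyphenyl]-2-hydroxy-N-methoxy-N-methylpropanamide | O[C@@H](C(=O)N(C)OC)Cc1c(O)cc(OCc2ccccc2)cc1OCc1ccccc1
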